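All runs are calculated with made-up constants, noise included.

If 3.00 equiv of reagent meet one equivalent of substrate, substrate is the limiting reagent and the flask heads for full conversion; the question is how far along that road it stands at 2.5 min.

| setting | winter | autumn | summer | flask |
|---|---|---|---|---|
| substrate | 2 mM | 2 mM | 2 mM | 2.0 mM |
| reagent | 3 equiv | 3 equiv | 4.5 equiv | 3.00 equiv |
| scavenger | 0.50 equiv | 2 equiv | 1 equiv | 1.00 equiv |
| remark | run made earlier | run made earlier | run made earlier |  |
| time |  |  |  | 2.5 min |

| run | time / s | substrate / % | target / % |
|---|---|---|---|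
| winter | 10.0 | 87 | 6 |
| winter | 20.0 | 78 | 10 |
| winter | 30.0 | 67 | 9 |
| winter | 50.0 | 57 | 8 |
| winter | 80.0 | 41 | 7 |
| winter | 90.0 | 38 | 3 |
| winter | 120 | 26 | 4 |
| autumn | 10.0 | 89 | 3 |
| autumn | 15.0 | 81 | 3 |
| autumn | 20.0 | 78 | 5 |
| autumn | 30.0 | 66 | 7 |
| autumn | 50.0 | 53 | 7 |
| autumn | 80.0 | 35 | 9 |
| autumn | 120 | 21 | 6 |
| summer | 10.0 | 83 | 8 |
| summer | 30.0 | 62 | 9 |
| summer | 60.0 | 35 | 9 |
| summer | 80.0 | 25 | 10 |
| summer | 120 | 17 | 7 |

(scatter of a reading: 2 percentage points)

- the earlier runs do not show how much of reagent is bound; that part of a forecast is a guess

1. part of the substrate that has reacted at 2.5 min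
2. share of the unused reagent that is free and not bound as idle adduct, at 2.5 min

The ladder starts with target. In the summer run its readings stay between 7% and 10% from 10.0 s to 120 s, while substrate falls from 83% to 17%. At the end of the winter run, substrate and target together leave 70.0% of the charge in something unread. Target therefore tells little about conversion, and the clock is the decay of substrate.

That decay is the next rung. The last reading of each run gives a number of halvings, and time over halvings gives a half-life. The summer value is scaled by 1.50 for its richer reagent, on the assumption that half-life goes as one over [reagent]. The mean is the carried quantity, the run half-life of substrate at 3.00 equiv of reagent: 61.8 s.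

The last rung is the asked time, which holds 2.43 such half-lives, so this reckoning gives 81.4% reacted. The forecast stands higher, at 84% (79% to 88%), reading that “the rate follows reagent, roughly first order”. Its free share is a guess, 80% (45% to 97%).

The flask gives 79.3% reacted, with 91.8% of the unused reagent free.

    intermediate ⇌ isomer of the product (K = 51.0, k = 0.520 s⁻¹)
    scavenger + released group → scavenged by-product (k = 550 M⁻¹ s⁻¹)
    substrate + reagent → intermediate + released group (k = 2.30 M⁻¹ s⁻¹)
    reagent + released group ⇌ idle adduct, settled at all times (K = 7700 M⁻¹)
    intermediate ⇌ target (K = 4.40, k = 1.00 s⁻¹)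

Over its whole run, substrate in the flask halved every 65.9 s, slower than the carried 61.8 s. The neighbouring flask with 0.80 mM of substrate keeps the equivalents, so its [reagent] is lower by a factor of 2.50 and the carried half-life stretches to 155 s. Its 2.5 min then hold 0.968 half-lives, which reckons to 48.9% reacted. That neighbour shows 51.1% reacted, and substrate, at 48.9%, holds the most of its charge at the end.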